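Zeta, delta and beta each start from 10 mM of Z and 8.00 mM of L and differ in temperature.

| flask | Z | L | temperature | time | remark |
|---|---|---|---|---|---|
| zeta | 10 mM | 8.00 mM | 60 °C | 5.0 h |  |
| delta | 10 mM | 8.00 mM |  | 5.0 h | at 60 °C until 4.0 h, from then on at 75 °C |
| beta | 10 mM | 8.00 mM | 75 °C | 5.0 h |  |

* which flask leads in amount of Z.L, in percent of the Z charged ("all alike" within 1.5 percentage points) (zeta / delta / beta / all alike)
* how much Z.L is there at the end, in percent of the Z charged: zeta
* how much Z.L is there at the end, in percent of the Z charged: delta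
* how much Z.L is there at the end, in percent of the Z charged: beta

- amounts and yields of Z.L count D too
- given per volume of solution although it is solid: D
- the constants hold at 60 °C; other temperatures follow from the activation energies and enthalpies

    L + J → L.J (k1 = 0.98 L mol⁻¹ s⁻¹, Ea1 = 56.0 kJ mol⁻¹)
    L + L.J ⇌ L.L.J (K2 = 130 L mol⁻¹, k2 = 0.045 L mol⁻¹ s⁻¹, Ea2 = 73.0 kJ mol⁻¹, ΔH2 = 15.0 kJ mol⁻¹)
    Z ⇌ J (K3 = 1.3, k3 = 4.5 × 10⁻⁴ s⁻¹, Ea3 = 96.0 kJ mol⁻¹, ΔH3 = −64.0 kJ mol⁻¹)
    L.J → Z.L (k4 = 0.0012 s⁻¹, Ea4 = 87.0 kJ mol⁻¹)
    Z + L → Z.L (k5 = 0.13 L mol⁻¹ s⁻¹, Ea5 = 43.0 kJ mol⁻¹)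
    L + J ⇌ X (K6 = 590 L mol⁻¹, k6 = 0.23 L mol⁻¹ s⁻¹, Ea6 = 49.0 kJ mol⁻¹, ΔH6 = −43.0 kJ mol⁻¹)
    D ⇌ Z.L, rate k7*(cs7 - [Z.L]) while solid is left; crystals form when [Z.L] > cs7 (cs7 = 0.84 mM, k7 = 0.071 s⁻¹)
    (constants at 60 °C)

Z.L forms from Z and L directly, or from Z by way of J and L.J, and by either route one Z.L takes one Z and one L. L is the limiting reagent, its charge being smaller than that of Z. So I reckon with c(L)/c(Z) at the charge, 80.0%, and call this the L ceiling: the yield of Z.L, D counted, once the L charged has gone into Z.L. To judge the time I look at the end of the uptake in zeta, at 60 °C, and I don't hold c(Z) at its charge, since Z also turns into J. The excess of Z over L, 2.00 mM, shares itself between Z and J by K3, which gives c(J) = 1.13 mM and c(Z) = 0.870 mM. Against these two, L has a pseudo-first-order half-life of 9.46 min. L.J going on to Z.L has a half-life of 9.63 min, and X going back to L and J one of 29.6 min. Each of these is shorter than the run of 5.0 h. So I commit to the ceiling for zeta, delta and beta, and I don't reckon any shortfall.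

The forecast says all alike, with 79.9% for zeta (range 78.5% to 80%), 80% for delta (range 79.3% to 80%) and 80% for beta (range 79.5% to 80%), on the ground that “every route ends irreversibly in Z.L”. For zeta its number stands level with my ceiling.

The simulation gives 79.9% in zeta, 80.0% in delta and 80.0% in beta, so the flasks come out all alike, as the forecast said.

The number to hold is the L ceiling of 80.0%, and zeta ends at 79.9%, level with it. In zeta, unbound L is down to 0.021% of its charge at 5.00 h, while Z stands at 8.71% and J at 11.3% of the Z charged. The neighbour of beta charged with 17 mM of Z keeps 8.00 mM of L, so its ceiling falls to 47.1%, and that flask ends at 47.1%.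

(The constants used here were set for the occasion; no experiment stands behind them.)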